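Ring A is first built as something else: a δ-lactone (O–C20–C10–C5–C4–C3) that carries an (E)-2-borylvinyl group (C2=C1) on C3. O-Silylation of this α-cyano lactone triggers a boat Ireland–Claisen rearrangement that forms C1–C10 as C3–O breaks, so the lactone turns into the cyclohexene of ring A. This one operation creates the quaternary spiro carbon C10 and the C1 carbinol centre (C–B, oxidised with retention) by chirality transfer from C3. It also distinguishes C20 (carboxyl) from C9 (nitrile). It exploits the 1,3-dioxygenated unit O–C1–C10–C20–O shared by ring A and the lactone ring. Knoevenagel lactonisation, a butadiene Diels–Alder reaction and a vinyl-radical cyclisation then add the remaining rings.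

Key step: step 7

Remark on the chemistry: atoms are labelled C1–C20 as in ent-kauranes. Compounds 9 and 10 are mixtures of epimers at the acidic carbon C10, which becomes planar in step 7, so this centre is left undefined in their SMILES.

Step 1
Reactants: 1 (S)-pantolactone
Product: 2 (3S)-4,4-dimethyloxolane-2,3-diol (lactol as anomer mixture)
Conditions: i-Bu2AlH (2.2 equiv), CH2Cl2, −78 °C; aq. Rochelle salt
Reagents that add atoms: none
Why: Partial lactone reduction with DIBAL-H stops at the lactol at −78 °C and leaves the carbinol centre (future C3, the only source of chirality for ring A) untouched.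

Step 2
Reactants: 2 (3S)-4,4-dimethyloxolane-2,3-diol
Product: 3 (3R)-2,2-dimethylpent-4-yne-1,3-diol
Conditions: dimethyl (1-diazo-2-oxopropyl)phosphonate (1.5 equiv), K2CO3 (3 equiv), MeOH, 0 °C → rt
Reagents that add atoms: dimethyl (1-diazo-2-oxopropyl)phosphonate COP(=O)(OC)C(=[N+]=[N-])C(C)=O
Why: Seyferth–Gilbert homologation in the Ohira–Bestmann version traps the open hydroxy aldehyde form of the lactol and adds C1 as the terminal alkyne carbon; C3 keeps its spatial arrangement, and only the descriptor changes because the priorities change.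

Step 3
Reactants: 3 (3R)-2,2-dimethylpent-4-yne-1,3-diol
Product: 4 (3R)-3-hydroxy-2,2-dimethylpent-4-ynal
Conditions: TEMPO (10 mol%), PhI(OAc)2 (1.1 equiv), CH2Cl2, rt; used crude
Reagents that add atoms: none
Why: Oxoammonium (TEMPO) oxidation is sterically biased towards the primary alcohol, so C5 becomes the aldehyde while the secondary propargylic C3–OH survives.

Step 4
Reactants: 4 (3R)-3-hydroxy-2,2-dimethylpent-4-ynal; 5 cyanoacetic acid
Product: 7 (6R)-6-ethynyl-5,5-dimethyl-2-oxo-5,6-dihydro-2H-pyran-3-carbonitrile, via cyanoacetate ester 6 (not isolated)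
Conditions: DCC (1.1 equiv), DMAP (10 mol%), CH2Cl2, 0 °C → rt; then Et3N (20 mol%), 4 Å MS, rt
Reagents that add atoms: none
Why: Steglich esterification of C3–OH followed by an intramolecular Knoevenagel condensation (six-membered ring, very acidic cyanoacetate CH2) brings in C20, C10 and C9 and gives the C5=C10 unsaturated lactone; no stereocentre is formed.

Step 5
Reactants: 7 (6R)-6-ethynyl-5,5-dimethyl-2-oxo-5,6-dihydro-2H-pyran-3-carbonitrile; 8 1,3-dioxolane
Product: 9 (4S,6R)-4-(1,3-dioxolan-2-yl)-6-ethynyl-5,5-dimethyl-2-oxooxane-3-carbonitrile (4,6-trans)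
Conditions: (n-Bu4N)4[W10O32] (2 mol%), 8/MeCN 1:1, 390 nm LED, rt
Reagents that add atoms: none
Why: Decatungstate-photocatalysed hydrogen-atom transfer gives the nucleophilic 1,3-dioxolan-2-yl radical, which adds in Giese fashion to the electron-poor C5 as the masked formyl carbon C6; it should enter axially, anti to the pseudo-axial C4 methyl group and trans to the pseudo-equatorial ethynyl group on C3, which sets C5.

Step 6
Reactants: 9 (4S,6R)-4-(1,3-dioxolan-2-yl)-6-ethynyl-5,5-dimethyl-2-oxooxane-3-carbonitrile
Product: 10 (4S,6R)-4-(1,3-dioxolan-2-yl)-5,5-dimethyl-2-oxo-6-[(E)-2-(4,4,5,5-tetramethyl-1,3,2-dioxaborolan-2-yl)ethenyl]oxane-3-carbonitrile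
Conditions: pinacolborane (1.5 equiv), Cy2BH (10 mol%), THF, rt
Reagents that add atoms: pinacolborane CC1(C)OBOC1(C)C
Why: Dicyclohexylborane-catalysed syn hydroboration of the terminal alkyne puts boron on the terminal carbon C1 and gives only the E alkene, the geometry that later defines C1; nitrile, lactone and acetal are inert to the neutral reagent.

Step 7
Reactants: 10 (E)-vinylboronate lactone
Product: 13 (1S,2S,6R)-1-cyano-6-(1,3-dioxolan-2-yl)-2-hydroxy-5,5-dimethylcyclohex-3-ene-1-carboxylic acid, via silyl ketene acetal 11 (not isolated), via allylboronate silyl ester 12 (not isolated)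
Conditions: KHMDS (1.05 equiv), Me3SiCl (1.5 equiv), THF/toluene, −78 °C → rt, then 90 °C; then NaBO3·4H2O, THF/H2O, 0 °C; mildly acidic work-up
Reagents that add atoms: sodium perborate [Na+].[O-]OB=O (oxygen on C1); chlorotrimethylsilane C[Si](C)(C)Cl (silyl groups of 11 and 12)
Why: Deprotonation of the acidic C10–H and O-silylation give ketene acetal 11 (an N-silyl ketenimine tautomer equilibrates with it and is a dead end), whose C10=C20–O–C3–C2=C1 array undergoes a [3,3]-sigmatropic shift that makes C1–C10 and breaks C3–O; perborate then turns the allylic C1–B bond of 12 into C1–OH with retention. The closest known reaction type is the Ireland–Claisen ring contraction of alkenyl lactone silyl ketene acetals to cycloalkenecarboxylic acids, combined with the known Ireland–Claisen rearrangement of boron-substituted allyl esters. Ring A (C1–C2–C3–C4–C5–C10) closes as a six-membered carbocycle out of the six-membered lactone through the only accessible, boat-shaped (bicyclo[2.2.2]octane-like) transition state, in which C4–C5 is the third bridge. C10 is set by suprafacial chirality transfer from C3: C1 must bond to the lactone face that carries the vinyl group, which is trans to the C5 dioxolanyl group, so C20 ends cis to C6; C1 is set by the E geometry of the vinylboronate, which places boron on the side of the C20 bridge and hence cis to C20. The step needs silylation at the lactone oxygen, no loss of CO2 and no retro-aldol opening of 13: the ring fixes the ketene acetal geometry, C20 stays a silyl ester while hot, and the oxidation is run cold and weakly basic on the carboxylate.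

Step 8
Reactants: 13 hydroxy acid
Product: 14 (1S,2S,6R)-2-acetoxy-1-cyano-6-(1,3-dioxolan-2-yl)-5,5-dimethylcyclohex-3-ene-1-carboxylic acid
Conditions: Ac2O (3 equiv), pyridine, DMAP (5 mol%), CH2Cl2, 0 °C → rt; aqueous work-up
Reagents that add atoms: acetic anhydride CC(=O)OC(C)=O
Why: DMAP-catalysed acetylation installs the final C1 acetate at once and removes the retro-aldol risk of the β-hydroxy nitrile; the transient mixed anhydride at C20 is hydrolysed on work-up.

Step 9
Reactants: 14 allylic acetate acid
Product: 15 (1S,2R,6S)-6-acetoxy-1-cyano-2-(1,3-dioxolan-2-yl)-3,3-dimethylcyclohexane-1-carboxylic acid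
Conditions: H2 (1 atm), 5% Rh/Al2O3, EtOAc, rt
Reagents that add atoms: none
Why: Heterogeneous hydrogenation over rhodium on alumina saturates C2=C3 with little tendency to hydrogenolyse the allylic acetate or to reduce the hindered nitrile; no stereocentre is formed.

Step 10
Reactants: 15 saturated acid
Product: 16 [(1S,2R,3R)-2-cyano-3-(1,3-dioxolan-2-yl)-2-(hydroxymethyl)-4,4-dimethylcyclohexyl] acetate
Conditions: BH3·SMe2 (2 equiv), THF, 0 °C → rt; aqueous work-up
Reagents that add atoms: none
Why: Borane reduces the free carboxylic acid (through the acyloxyborane) much faster than nitrile, acetate or acetal and so turns C20 into CH2OH, and the non-basic medium disfavours acetyl migration from O1 to O20.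

Step 11
Reactants: 16 hydroxymethyl nitrile
Product: 17 [(1S,2R,3R)-3-(1,3-dioxolan-2-yl)-2-formyl-2-(hydroxymethyl)-4,4-dimethylcyclohexyl] acetate
Conditions: Cp2Zr(H)Cl (2.5 equiv), THF, rt, 30 min; wet SiO2 or aq. citric acid
Reagents that add atoms: water O
Why: Hydrozirconation of the linear, sterically accessible C9 nitrile stops at the imine oxidation level and hydrolysis gives the C9 aldehyde, while acetate and acetal are left alone by the Schwartz reagent.

Step 12
Reactants: 18 tert-butyl acetate; 19 ethyl 3-(trimethylsilyl)prop-2-ynoate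
Product: 20 tert-butyl 3-oxo-5-(trimethylsilyl)pent-4-ynoate
Conditions: LDA (2.1 equiv), 18 (2.1 equiv), THF, −78 °C; then 19; aq. HCl quench
Reagents that add atoms: none
Why: Crossed Claisen condensation of the lithium enolate of 18 with the alkynoate, in which the silyl cap shields the β-carbon from conjugate addition and the second equivalent of enolate deprotonates the product.

Step 13
Reactants: 17 hydroxy aldehyde; 20 tert-butyl 3-oxo-5-(trimethylsilyl)pent-4-ynoate
Product: 22 7-acetoxy-11-(1,3-dioxolan-2-yl)-10,10-dimethyl-4-[3-(trimethylsilyl)prop-2-ynoyl]-2-oxaspiro[5.5]undec-4-en-3-one (C20 cis to OAc and to the dioxolanyl group), via keto ester 21 (not isolated)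
Conditions: toluene, 110 °C (loss of t-BuOH); then Et3N (20 mol%), 4 Å MS, rt
Reagents that add atoms: none
Why: Neutral thermal transacylation of the tert-butyl β-keto ester by the C20 alcohol, then a base-catalysed intramolecular Knoevenagel condensation on the non-enolisable C9 aldehyde, closes the δ-lactone ring (C7–O–C20–C10–C9–C8) and gives a doubly activated C8=C9 bond; C10 is unchanged.

Step 14
Reactants: 22 spirolactone dienophile; 23 buta-1,3-diene
Product: 24 Diels–Alder adduct (lactone ring cis-fused at C8–C9 to a cyclohexene with C12=C13; H-9 and the C15 acyl group on the same face; C11 anti to C5)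
Conditions: 23 (excess), ZnCl2 (1.5 equiv), CH2Cl2/Et2O, sealed tube, 0 °C → rt
Reagents that add atoms: none
Why: Lewis-acid-promoted Diels–Alder reaction of a chelated 3-acyl-5,6-dihydropyran-2-one, which is far more electron-poor than the silyl-capped alkyne; suprafacial addition makes C14–C8 and C11–C9 cis, as the target requires, and the diene should approach the lactone face flanked by C1 (flat, small acetate oxygen) and not the face covered by C5 and its dioxolane, which sets C8 and C9 relative to C10.

Step 15
Reactants: 24 Diels–Alder adduct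
Product: 25 (15S)-propargylic alcohol of 24
Conditions: Ru[(S,S)-TsDPEN](p-cymene) (5 mol%), i-PrOH, rt
Reagents that add atoms: none
Why: Noyori asymmetric transfer hydrogenation of an alkynyl ketone under catalyst control, with the alkynyl group in the role of the aryl group and the quaternary C8 in that of the alkyl group, should give the (15S) alcohol; the base-free medium spares lactone, acetate and alkene.

Step 16
Reactants: 25 (15S)-propargylic alcohol
Product: 26 terminal alkyne (C17–H)
Conditions: n-Bu4NF (1.1 equiv), AcOH (1.2 equiv), THF, 0 °C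
Reagents that add atoms: none
Why: Buffered fluoride cleaves only the C(sp)–Si bond (protodesilylation), and the acetic acid buffer protects acetate and lactone from basic fluoride.

Step 17
Reactants: 26 terminal alkyne
Product: 27 tetracyclic vinylstannane (bicyclo[3.2.1]octane closed; C17 bears SnBu3; E/Z mixture)
Conditions: n-Bu3SnH (1.5 equiv), AIBN (0.2 equiv), benzene, 80 °C
Reagents that add atoms: tributyltin hydride CCCC[SnH](CCCC)CCCC
Why: The stannyl radical adds to the terminal carbon C17 and the C16 vinyl radical closes 5-exo-trig onto C13 of the C12=C13 bond (vinyl radical cyclisation); the short C15–C8–C14 tether allows bonding on one face only, which sets C13, and the C12 radical is reduced by the tin hydride.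

Step 18
Reactants: 27 tetracyclic vinylstannane
Product: 28 target CNP0117386.1 (6,7-seco-ent-kaur-16-ene 7,20-lactone with 1-OAc cis to C20, (15R)-OH and the C6 aldehyde)
Conditions: 1 M aq. HCl, THF, rt
Reagents that add atoms: water O
Why: Dilute acid protodestannylates the vinylstannane by ipso protonation to the exocyclic C16=C17 methylene group and hydrolyses the dioxolane to the C6 aldehyde, under conditions that should leave acetate, lactone, allylic alcohol and C5 untouched.

Compound list
1 | (S)-pantolactone, (3S)-3-hydroxy-4,4-dimethyloxolan-2-one | CC1(C)COC(=O)[C@H]1O | starting material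
2 | (3S)-4,4-dimethyloxolane-2,3-diol | CC1(C)COC(O)[C@H]1O | intermediate
3 | (3R)-2,2-dimethylpent-4-yne-1,3-diol | C#C[C@@H](O)C(C)(C)CO | intermediate
4 | (3R)-3-hydroxy-2,2-dimethylpent-4-ynal | C#C[C@@H](O)C(C)(C)C=O | intermediate
5 | cyanoacetic acid | N#CCC(=O)O | starting material
6 | (3R)-4,4-dimethyl-5-oxopent-1-yn-3-yl cyanoacetate | C#C[C@@H](OC(=O)CC#N)C(C)(C)C=O | intermediate
7 | (6R)-6-ethynyl-5,5-dimethyl-2-oxo-5,6-dihydro-2H-pyran-3-carbonitrile | C#C[C@H]1OC(=O)C(C#N)=CC1(C)C | intermediate
8 | 1,3-dioxolane | C1COCO1 | starting material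
9 | (4S,6R)-4-(1,3-dioxolan-2-yl)-6-ethynyl-5,5-dimethyl-2-oxooxane-3-carbonitrile | C#C[C@H]1OC(=O)C(C#N)[C@H](C2OCCO2)C1(C)C | intermediate
10 | (E)-vinylboronate lactone (pinacol boronate on C1) | CC1(C)OB(/C=C/[C@H]2OC(=O)C(C#N)[C@H](C3OCCO3)C2(C)C)OC1(C)C | intermediate
11 | O-trimethylsilyl ketene acetal of 10 | CC1(C)OB(/C=C/[C@H]2OC(O[Si](C)(C)C)=C(C#N)[C@H](C3OCCO3)C2(C)C)OC1(C)C | intermediate
12 | trimethylsilyl ester of the ring A allylboronate (B on C1, cis to C20) | C[Si](C)(C)OC(=O)[C@@]1(C#N)[C@@H](B2OC(C)(C)C(C)(C)O2)C=CC(C)(C)[C@H]1C1OCCO1 | intermediate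
13 | (1S,2S,6R)-1-cyano-6-(1,3-dioxolan-2-yl)-2-hydroxy-5,5-dimethylcyclohex-3-ene-1-carboxylic acid (CO2H, OH and dioxolanyl all cis) | OC(=O)[C@@]1(C#N)[C@@H](O)C=CC(C)(C)[C@H]1C1OCCO1 | intermediate
14 | (1S,2S,6R)-2-acetoxy-1-cyano-6-(1,3-dioxolan-2-yl)-5,5-dimethylcyclohex-3-ene-1-carboxylic acid | OC(=O)[C@@]1(C#N)[C@@H](OC(C)=O)C=CC(C)(C)[C@H]1C1OCCO1 | intermediate
15 | (1S,2R,6S)-6-acetoxy-1-cyano-2-(1,3-dioxolan-2-yl)-3,3-dimethylcyclohexane-1-carboxylic acid | OC(=O)[C@@]1(C#N)[C@@H](OC(C)=O)CCC(C)(C)[C@H]1C1OCCO1 | intermediate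
16 | [(1S,2R,3R)-2-cyano-3-(1,3-dioxolan-2-yl)-2-(hydroxymethyl)-4,4-dimethylcyclohexyl] acetate | OC[C@@]1(C#N)[C@@H](OC(C)=O)CCC(C)(C)[C@H]1C1OCCO1 | intermediate
17 | [(1S,2R,3R)-3-(1,3-dioxolan-2-yl)-2-formyl-2-(hydroxymethyl)-4,4-dimethylcyclohexyl] acetate | OC[C@@]1(C=O)[C@@H](OC(C)=O)CCC(C)(C)[C@H]1C1OCCO1 | intermediate
18 | tert-butyl acetate | CC(=O)OC(C)(C)C | starting material
19 | ethyl 3-(trimethylsilyl)prop-2-ynoate | CCOC(=O)C#C[Si](C)(C)C | starting material
20 | tert-butyl 3-oxo-5-(trimethylsilyl)pent-4-ynoate | CC(C)(C)OC(=O)CC(=O)C#C[Si](C)(C)C | intermediate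
21 | 3-oxo-5-(trimethylsilyl)pent-4-ynoate ester of the C20 alcohol of 17 | C[Si](C)(C)C#CC(=O)CC(=O)OC[C@@]1(C=O)[C@@H](OC(C)=O)CCC(C)(C)[C@H]1C1OCCO1 | intermediate
22 | 7-acetoxy-11-(1,3-dioxolan-2-yl)-10,10-dimethyl-4-[3-(trimethylsilyl)prop-2-ynoyl]-2-oxaspiro[5.5]undec-4-en-3-one | O=C1OC[C@@]2(C=C1C(=O)C#C[Si](C)(C)C)[C@@H](OC(C)=O)CCC(C)(C)[C@H]2C1OCCO1 | intermediate
23 | buta-1,3-diene | C=CC=C | starting material
24 | Diels–Alder adduct (rings A, lactone and C; C15 ynone on C8) | C1=CC[C@@H]2[C@@](C1)(C(=O)C#C[Si](C)(C)C)C(=O)OC[C@]23[C@@H](OC(C)=O)CCC(C)(C)[C@H]3C1OCCO1 | intermediate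
25 | (15S)-propargylic alcohol | C1=CC[C@@H]2[C@@](C1)([C@H](O)C#C[Si](C)(C)C)C(=O)OC[C@]23[C@@H](OC(C)=O)CCC(C)(C)[C@H]3C1OCCO1 | intermediate
26 | (15R)-propargylic alcohol with terminal alkyne | C1=CC[C@@H]2[C@@](C1)([C@H](O)C#C)C(=O)OC[C@]23[C@@H](OC(C)=O)CCC(C)(C)[C@H]3C1OCCO1 | intermediate
27 | tetracyclic vinylstannane (C6 still a dioxolane) | CCCC[Sn](CCCC)(CCCC)C=C1[C@@H]2CC[C@@H]3[C@](C2)(C(=O)OC[C@]32[C@@H](OC(C)=O)CCC(C)(C)[C@H]2C2OCCO2)[C@@H]1O | intermediate
28 | CNP0117386.1 | C=C1[C@@H]2CC[C@@H]3[C@](C2)(C(=O)OC[C@]32[C@@H](OC(C)=O)CCC(C)(C)[C@H]2C=O)[C@@H]1O | target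

Total step count: 18. Longest linear sequence: 17 (steps 1–11 and 13–18; step 12 is a one-step branch).

Steps most likely to fail

Step 7. The rearrangement may be too slow. The ketene acetal is stabilised by the nitrile and may rest as the N-silyl tautomer. The boryl group is an acceptor at the allyl terminus, and the new bond joins two crowded carbons. Prolonged heating could then cause desilylation or loss of CO2, and the β-hydroxy nitrile could ring-open by retro-aldol cleavage during the oxidation.
The fallback sets out from 10 and comes back at 14. It puts the oxygen on C1 before the rearrangement, as a donor. Copper diacetate-mediated oxidative acetoxylation of the alkenylboronate (Chan–Lam type; Cu(OAc)2, pyridine, MeCN, air) gives the (E)-enol acetate lactone F1 with retention of geometry. Neutral silylation with N,O-bis(trimethylsilyl)acetamide in warm toluene touches only the far more acidic C10–H. The donor-accelerated [3,3] shift through the same boat gives the silyl ester of the allylic acetate F2. Mild aqueous hydrolysis delivers 14 directly, so no free β-hydroxy acid is ever formed.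

Step 14. The cycloaddition may stall because C9 is neopentyl and flanked by the equatorial groups on C1 and C5. Facial selectivity may also be poor, because the two lactone faces differ only in acetate oxygen against dioxolanyl carbon.
The fallback sets out from 22 and comes back at 24. It builds ring C stepwise with smaller reagents. Hosomi–Sakurai conjugate allylation (allyltrimethylsilane, BF3·OEt2, CH2Cl2, −78 °C) adds C11–C13 to C9 and gives the C9-allyl β-keto lactone F3. Tsuji–Trost allylation of this soft nucleophile (allyl methyl carbonate, Pd(PPh3)4, THF) quaternises C8. This should occur cis to the C9 allyl group, since the other face carries C5 with its acetal in a syn-axial position, and it gives the C8,C9-diallyl lactone F4. Ring-closing metathesis with the second-generation Grubbs catalyst then closes the C12=C13 cyclohexene of 24.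

Step 13. The aldol addition to the very hindered C9 aldehyde may be sluggish. The amine may add to the ynone, and the free C20 alcohol may take over the acetyl group from O1 on heating.
The fallback sets out from 17 and comes back at 22. It forms the ring with a more reactive, alkyne-free methylene compound and attaches the alkyne afterwards. Knoevenagel condensation with Meldrum's acid (piperidinium acetate, rt) gives the alkylidene Meldrum's acid F5. The C20 alcohol opens it intramolecularly to the spirolactone carboxylic acid F6. Oxalyl chloride with catalytic DMF gives the acid chloride F7. An acyl Sonogashira coupling with trimethylsilylacetylene (PdCl2(PPh3)2, CuI, Et3N) gives 22.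

Further compounds
F1 | step 7 | (4S,6R)-6-[(E)-2-acetoxyethenyl]-4-(1,3-dioxolan-2-yl)-5,5-dimethyl-2-oxooxane-3-carbonitrile | CC(=O)O/C=C/[C@H]1OC(=O)C(C#N)[C@H](C2OCCO2)C1(C)C
F2 | step 7 | trimethylsilyl ester of 14 | C[Si](C)(C)OC(=O)[C@@]1(C#N)[C@@H](OC(C)=O)C=CC(C)(C)[C@H]1C1OCCO1
F3 | step 14 | C9-allyl β-keto lactone (C8 enolisable) | C=CC[C@@H]1C(C(=O)C#C[Si](C)(C)C)C(=O)OC[C@]12[C@@H](OC(C)=O)CCC(C)(C)[C@H]2C1OCCO1
F4 | step 14 | C8,C9-diallyl lactone (allyl groups cis) | C=CC[C@@H]1[C@@](CC=C)(C(=O)C#C[Si](C)(C)C)C(=O)OC[C@]12[C@@H](OC(C)=O)CCC(C)(C)[C@H]2C1OCCO1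
F5 | step 13 | alkylidene Meldrum's acid of 17 | OC[C@@]1(C=C2C(=O)OC(C)(C)OC2=O)[C@@H](OC(C)=O)CCC(C)(C)[C@H]1C1OCCO1
F6 | step 13 | spirolactone carboxylic acid (CO2H on C8) | O=C1OC[C@@]2(C=C1C(=O)O)[C@@H](OC(C)=O)CCC(C)(C)[C@H]2C1OCCO1
F7 | step 13 | acid chloride of F6 | O=C1OC[C@@]2(C=C1C(=O)Cl)[C@@H](OC(C)=O)CCC(C)(C)[C@H]2C1OCCO1
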